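**Retrosynthetic overview**
- Last, the two ring A bromines go in by OH-directed para/ortho bromination of 2-(2,4-dibromophenoxy)phenol. Ring B is bought complete, with both bromines, as 2,4-dibromophenol.
- Ring A is the only ring formed. The phenol comes from DDQ aromatisation of the silyl dienol ether of a 6-aryloxycyclohex-2-enone, which comes from decarboxylation of a tert-butyl 1-aryloxy-2-oxocyclohex-3-ene-1-carboxylate.
- That cyclohexenone comes from an intramolecular aldol condensation (bond C2–C3) of a keto aldehyde. The keto aldehyde comes from an intermolecular Michael addition (key C–C bond, C5–C6) of tert-butyl 2-aryloxyacetoacetate to acrolein.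
- The diaryl-ether C–O bond comes from SN2 attack of 2,4-dibromophenoxide on tert-butyl 2-chloroacetoacetate. It is made before ring A exists, so no metal-catalysed coupling ever meets a C–Br bond.

Assumption: the SMILES has no stereocentre and the diaryl ether rotates freely, so the target is achiral and there is no enantiomer to select. All chiral intermediates are racemates whose stereocentres vanish on aromatisation.

**Step 1**
Reactants: 1 tert-butyl acetoacetate
Product: 2 tert-butyl 2-chloro-3-oxobutanoate (racemic)
Conditions: SO2Cl2 (1.0 equiv), CH2Cl2, 0 °C to rt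
Reagents that add atoms: sulfuryl chloride, ClS(Cl)(=O)=O
Why: Electrophilic α-chlorination of the β-keto ester enol stops at the monochloride with one equivalent, the tert-butyl ester survives the short cold exposure to acid, and the new stereocentre is racemic and enolisable.

**Step 2**
Reactants: 2 tert-butyl 2-chloro-3-oxobutanoate; 3 2,4-dibromophenol
Product: 4 tert-butyl 2-(2,4-dibromophenoxy)-3-oxobutanoate (racemic)
Conditions: K2CO3 (1.5 equiv), acetone, reflux
Reagents that add atoms: none
Why: Williamson-type SN2 displacement of the doubly carbonyl-activated chloride by the phenoxide sets the future diaryl-ether oxygen without any metal catalyst, and the stereocentre stays racemic and enolisable.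

**Step 3**
Reactants: 4 tert-butyl 2-(2,4-dibromophenoxy)-3-oxobutanoate; 5 acrolein (1.3 equiv, freshly distilled)
Product: 6 tert-butyl 2-acetyl-2-(2,4-dibromophenoxy)-5-oxopentanoate (racemic)
Conditions: Et3N (10 mol%), CH2Cl2, 0 °C to rt
Reagents that add atoms: none
Why: In this base-catalysed intermolecular Michael addition the stabilised enolate of the acidic α-aryloxy β-keto ester adds 1,4 to acrolein and forges C5–C6 of ring A, and the quaternary stereocentre forms as a racemate that is erased at step 6.

**Step 4**
Reactants: 6 tert-butyl 2-acetyl-2-(2,4-dibromophenoxy)-5-oxopentanoate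
Product: 8 tert-butyl 1-(2,4-dibromophenoxy)-2-oxocyclohex-3-ene-1-carboxylate (racemic), via ketol 7 (not isolated)
Conditions: piperidine (20 mol%), AcOH (20 mol%), 4 Å molecular sieves, toluene, 60 °C
Reagents that add atoms: none
Why: In this intramolecular aldol condensation (the closing half of a Robinson-type annulation) only attack of the acetyl CH3 on the aldehyde gives a six-membered ring, every alternative being four-membered, and the carbinol stereocentre of the ketol is lost on dehydration.

**Step 5**
Reactants: 8 tert-butyl 1-(2,4-dibromophenoxy)-2-oxocyclohex-3-ene-1-carboxylate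
Product: 10 6-(2,4-dibromophenoxy)cyclohex-2-en-1-one (racemic), via keto acid 9 (not isolated)
Conditions: TFA/CH2Cl2 (1:3), 0 °C to rt; evaporate with toluene; then toluene, 60 °C until gas evolution ends
Reagents that add atoms: none
Why: Acidolysis of the tert-butyl ester followed by six-centre decarboxylation of the β-keto acid removes the activating group without the hydroxide or alkoxide that would cause retro-Claisen opening of the non-enolisable β-keto ester, and C6 is reprotonated without selectivity (racemic).

**Step 6**
Reactants: 10 6-(2,4-dibromophenoxy)cyclohex-2-en-1-one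
Product: 12 1-(2,4-dibromophenoxy)-2-(trimethylsilyloxy)cyclohexa-1,3-diene, via lithium dienolate 11 (not isolated)
Conditions: LiN(SiMe3)2 (1.1 equiv), THF, −78 °C; then Me3SiCl (1.5 equiv), −78 to 0 °C; cold NaHCO3 wash, used crude
Reagents that add atoms: chlorotrimethylsilane, C[Si](C)(C)Cl
Why: Kinetic α'-deprotonation at C6 (acidified by the aryloxy group) and O-silylation give the 2-silyloxy-1,3-diene, which puts the aryloxy group on an sp2 carbon where it cannot be eliminated and removes the last stereocentre.

**Step 7**
Reactants: 12 1-(2,4-dibromophenoxy)-2-(trimethylsilyloxy)cyclohexa-1,3-diene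
Product: 14 2-(2,4-dibromophenoxy)phenol, via aryl silyl ether 13 (not isolated)
Conditions: DDQ (1.1 equiv), toluene, 0 °C to rt; filter; then 1 M aq. HCl, THF, rt
Reagents that add atoms: none
Why: DDQ dehydrogenation (hydride abstraction from a ring CH2 to an oxygen-stabilised cation, then proton loss) of a cyclohexa-1,3-diene is driven by aromatisation, and dilute acid cleaves the labile aryl trimethylsilyl ether.

**Step 8**
Reactants: 14 2-(2,4-dibromophenoxy)phenol
Product: 16 2,4-dibromo-6-(2,4-dibromophenoxy)phenol, via tribromide 15 (not isolated)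
Conditions: Br2 (2.05 equiv), AcOH, 15 °C to rt
Reagents that add atoms: bromine, BrBr
Why: In this electrophilic aromatic bromination the free OH, the strongest donor, directs first para and then to its only open ortho site, while ring B is deactivated by its two bromines, so two equivalents stop at the tetrabromide.

**Compound list**
1 | tert-butyl acetoacetate | CC(=O)CC(=O)OC(C)(C)C | starting material
2 | tert-butyl 2-chloro-3-oxobutanoate (racemic) | CC(=O)C(Cl)C(=O)OC(C)(C)C | intermediate
3 | 2,4-dibromophenol | Oc1ccc(Br)cc1Br | starting material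
4 | tert-butyl 2-(2,4-dibromophenoxy)-3-oxobutanoate (racemic) | CC(=O)C(Oc1ccc(Br)cc1Br)C(=O)OC(C)(C)C | intermediate
5 | acrolein | C=CC=O | starting material
6 | tert-butyl 2-acetyl-2-(2,4-dibromophenoxy)-5-oxopentanoate (racemic) | CC(=O)C(CCC=O)(Oc1ccc(Br)cc1Br)C(=O)OC(C)(C)C | intermediate
7 | ketol: tert-butyl 1-(2,4-dibromophenoxy)-4-hydroxy-2-oxocyclohexane-1-carboxylate (racemic, diastereomer mixture) | CC(C)(C)OC(=O)C1(Oc2ccc(Br)cc2Br)CCC(O)CC1=O | intermediate
8 | tert-butyl 1-(2,4-dibromophenoxy)-2-oxocyclohex-3-ene-1-carboxylate (racemic) | CC(C)(C)OC(=O)C1(Oc2ccc(Br)cc2Br)CCC=CC1=O | intermediate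
9 | keto acid: 1-(2,4-dibromophenoxy)-2-oxocyclohex-3-ene-1-carboxylic acid (racemic) | OC(=O)C1(Oc2ccc(Br)cc2Br)CCC=CC1=O | intermediate
10 | 6-(2,4-dibromophenoxy)cyclohex-2-en-1-one (racemic) | O=C1C=CCCC1Oc1ccc(Br)cc1Br | intermediate
11 | lithium dienolate: lithium 2-(2,4-dibromophenoxy)cyclohexa-1,5-dien-1-olate | [Li+].[O-]C1=C(Oc2ccc(Br)cc2Br)CCC=C1 | intermediate
12 | 1-(2,4-dibromophenoxy)-2-(trimethylsilyloxy)cyclohexa-1,3-diene | C[Si](C)(C)OC1=C(Oc2ccc(Br)cc2Br)CCC=C1 | intermediate
13 | aryl silyl ether: [2-(2,4-dibromophenoxy)phenoxy]trimethylsilane | C[Si](C)(C)Oc1ccccc1Oc1ccc(Br)cc1Br | intermediate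
14 | 2-(2,4-dibromophenoxy)phenol | Oc1ccccc1Oc1ccc(Br)cc1Br | intermediate
15 | tribromide: 4-bromo-2-(2,4-dibromophenoxy)phenol | Oc1ccc(Br)cc1Oc1ccc(Br)cc1Br | intermediate
16 | 2,4-dibromo-6-(2,4-dibromophenoxy)phenol (achiral) | Oc1c(Br)cc(Br)cc1Oc1ccc(Br)cc1Br | target

**Total step count:** 8. **Longest linear sequence:** 8 steps (1 to 16). Compounds 3 and 5 enter as bought.

**Three steps most likely to fail**

Step 2. K2CO3 also turns 2 into an unreactive enolate, and the hindered, weakly nucleophilic phenoxide may convert poorly. The fallback sets out from 1 and comes back to the route at 4, bypassing 2. Regitz diazo transfer onto 1 (4-acetamidobenzenesulfonyl azide, Et3N, MeCN, 0 °C to rt) gives tert-butyl 2-diazo-3-oxobutanoate F1. Rh2(OAc)4 (1 mol%) in refluxing CH2Cl2 then inserts the derived carbenoid into the O–H bond of 3, which gives 4 under neutral conditions.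

Step 4. The secondary amine can attack the acetyl group of the non-enolisable β-dicarbonyl 6 (retro-Claisen deacetylation) or provoke a retro-Michael reaction. The fallback sets out from 6 and comes back at 8, replacing the amine-catalysed condensation by addition, activation and elimination. Catalytic DBU in dilute THF at 0 °C closes 6 to ketol 7, which is isolated this time. MsCl and Et3N in CH2Cl2 at 0 °C convert it into tert-butyl 1-(2,4-dibromophenoxy)-4-(methylsulfonyloxy)-2-oxocyclohexane-1-carboxylate F2. Excess Et3N or DBU then eliminates the mesylate by E1cB to give 8.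

Step 5. Enone 10 stands at the oxidation level of phenol plus 3, so γ-enolisation followed by loss of 2,4-dibromophenol would destroy the ether link. The fallback sets out from 8 and comes back at 14, oxidising before decarboxylating so that 10 and 12 are never formed.
- t-BuMe2SiOTf and Et3N in CH2Cl2 at 0 °C can only deprotonate the γ-position of 8, giving tert-butyl 2-(tert-butyldimethylsilyloxy)-1-(2,4-dibromophenoxy)cyclohexa-2,4-diene-1-carboxylate F3.
- DDQ in toluene at rt dehydrogenates F3 to tert-butyl 1-(2,4-dibromophenoxy)-2-oxocyclohexa-3,5-diene-1-carboxylate F4.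
- TFA in CH2Cl2 cleaves the ester to 1-(2,4-dibromophenoxy)-2-oxocyclohexa-3,5-diene-1-carboxylic acid F5, which decarboxylates spontaneously with aromatisation to 14.

**Further compounds**
F1 | step 2 | tert-butyl 2-diazo-3-oxobutanoate | CC(=O)C(=[N+]=[N-])C(=O)OC(C)(C)C
F2 | step 4 | tert-butyl 1-(2,4-dibromophenoxy)-4-(methylsulfonyloxy)-2-oxocyclohexane-1-carboxylate (racemic, diastereomer mixture) | CC(C)(C)OC(=O)C1(Oc2ccc(Br)cc2Br)CCC(OS(C)(=O)=O)CC1=O
F3 | step 5 | tert-butyl 2-(tert-butyldimethylsilyloxy)-1-(2,4-dibromophenoxy)cyclohexa-2,4-diene-1-carboxylate (racemic) | CC(C)(C)OC(=O)C1(Oc2ccc(Br)cc2Br)CC=CC=C1O[Si](C)(C)C(C)(C)C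
F4 | step 5 | tert-butyl 1-(2,4-dibromophenoxy)-2-oxocyclohexa-3,5-diene-1-carboxylate (racemic) | CC(C)(C)OC(=O)C1(Oc2ccc(Br)cc2Br)C=CC=CC1=O
F5 | step 5 | 1-(2,4-dibromophenoxy)-2-oxocyclohexa-3,5-diene-1-carboxylic acid (racemic) | OC(=O)C1(Oc2ccc(Br)cc2Br)C=CC=CC1=O
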